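**Plan**

- Retrosynthesis: the C8 phenol is carried as a methyl ether and the lactone is opened at C1–O2. The benzene ring is then cut at C8–C8a and C4a–C5. The open chain is cut at C1–C8a (acetylide carboxylation), C3–C4 (aldehyde propargylation) and the side-chain C5'–C6' bond (acetylide alkylation).
- Enabling feature: the carbocycle C4a–C5–C6–C7–C8–C8a carries oxygen only at C8 and carbon substituents only on the adjacent pair C8a (C1 carbonyl) and C4a (C4). C8a/C4a therefore map onto the two sp carbons of a 2-alkynoate, and C8–C7–C6–C5 onto a 1-methoxy-1,3-diene whose extra CH2CH2 bridge leaves as ethylene.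
- Forward order: the chain is assembled first (steps 1–6), the benzene ring is made in step 7, the lactone ring is closed in step 8 and the phenol is freed in step 9.
- Stereochemistry: C3 (R) is set by catalyst-controlled Si-face propargylation of the C16 aldehyde and no later step breaks a bond at it. The E-alkene comes from anti reduction of an internal alkyne.

Key step: step 7

Assumption: in the phosphoric-acid-catalysed allenylboration the (S)-acid is taken to direct attack to the Si face of an unbranched aldehyde (mirror image of the Re-face preference associated with the (R)-acid); the configuration of 11 is to be confirmed by Mosher ester analysis before material is carried forward.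

**Route**

Step 1
Reactants: 1 1-decyne; 2 6-bromohexan-1-ol
Product: 6 hexadec-7-yn-1-ol, via lithium dec-1-ynide 3 (not isolated), via lithium 6-bromohexan-1-olate 4 (not isolated), via lithium hexadec-7-yn-1-olate 5 (not isolated)
Conditions: n-BuLi, THF, −78 → 0 °C (1 and 2 deprotonated in separate flasks); combine, DMPU, 0 °C → rt; H2O
Reagents that add atoms: none
Why: SN2 alkylation of a lithium acetylide by a primary bromide in a dipolar cosolvent, with the hydroxyl carried as its lithium alkoxide so that no protecting group is needed, a tactic established for omega-bromo alcohols and omega-bromo acids.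

Step 2
Reactants: 6 hexadec-7-yn-1-ol
Product: 7 (7E)-hexadec-7-en-1-ol
Conditions: Na, NH3(l)/THF, −33 °C; then solid NH4Cl
Reagents that add atoms: none
Why: Dissolving-metal reduction of an internal alkyne, in which the vinyl radical/anion relaxes to the trans geometry before the second protonation, should give the E-alkene with the hydroxyl as a spectator.

Step 3
Reactants: 7 (7E)-hexadec-7-en-1-ol
Product: 8 (7E)-hexadec-7-enal
Conditions: TEMPO (10 mol%), PhI(OAc)2 (1.1 equiv), CH2Cl2, rt; used at once
Reagents that add atoms: none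
Why: TEMPO-catalysed oxidation through the oxoammonium ion, with PhI(OAc)2 as terminal oxidant, stops at the aldehyde and does not touch the isolated alkene.

Step 4
Reactants: 8 (7E)-hexadec-7-enal; 9 allenylboronic acid pinacol ester
Product: 11 (4R,10E)-nonadec-10-en-1-yn-4-ol, via pinacol borate ester 10 (not isolated)
Conditions: 9 (1.5 equiv), (S)-TRIP [(S)-3,3'-bis(2,4,6-triisopropylphenyl)-1,1'-binaphthyl-2,2'-diyl hydrogen phosphate] (5 mol%), 4 Å molecular sieves, toluene, −20 °C; H2O work-up
Reagents that add atoms: none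
Why: Chiral Brønsted acid-catalysed asymmetric propargylation (allenylboration), in which the phosphoric acid binds the boronate oxygen and the formyl hydrogen in a closed six-membered SE2' transition state, so the allenyl gamma carbon is delivered to the Si face of the aldehyde and the new C–O stereocentre is set as R by the catalyst.

Step 5
Reactants: 11 (4R,10E)-nonadec-10-en-1-yn-4-ol
Product: 12 tert-butyl(dimethyl){[(4R,10E)-nonadec-10-en-1-yn-4-yl]oxy}silane
Conditions: TBSCl, imidazole, DMF, rt
Reagents that add atoms: tert-butyldimethylsilyl chloride, CC(C)(C)[Si](C)(C)Cl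
Why: Imidazole-promoted silylation of a secondary alcohol gives an ether that should withstand the acetylide chemistry and the thermal step and is later removed by fluoride.

Step 6
Reactants: 12 tert-butyl(dimethyl){[(4R,10E)-nonadec-10-en-1-yn-4-yl]oxy}silane
Product: 14 methyl (5R,11E)-5-(tert-butyldimethylsilyloxy)icos-11-en-2-ynoate, via lithium acetylide 13 (not isolated)
Conditions: n-BuLi, THF, −78 °C; ClCO2Me, −78 → 0 °C
Reagents that add atoms: methyl chloroformate, COC(=O)Cl
Why: Deprotonation of the terminal alkyne and C-acylation of the acetylide with a chloroformate is the standard entry to 2-alkynoates, and the low temperature avoids gamma-deprotonation of the product.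

Step 7
Reactants: 14 methyl (5R,11E)-5-(tert-butyldimethylsilyloxy)icos-11-en-2-ynoate; 15 1-methoxycyclohexa-1,3-diene
Product: 17 methyl 2-methoxy-6-[(2R,8E)-2-(tert-butyldimethylsilyloxy)heptadec-8-en-1-yl]benzoate, via bicyclo[2.2.2]octadiene adduct 16 (not isolated)
Conditions: freshly distilled 15 (4 equiv), BHT (cat.), neat, sealed tube under argon, 140 °C then 200 °C
Reagents that add atoms: none
Why: A normal-electron-demand [4+2] cycloaddition between the electron-rich methoxydiene 15 and the electron-poor alkyne of 14 forms C8–C8a and C4a–C5 in one intermolecular event and gives the bicyclo[2.2.2]octa-2,5-diene 16; further heating expels the CH2CH2 bridge as ethylene by retro-[4+2], so the benzene ring is closed by cycloaddition and revealed by cycloreversion. The closest known reaction is the Alder–Rickert synthesis of 6-substituted salicylate ethers from 1-alkoxycyclohexa-1,3-dienes and 2-alkynoates. The selectivity needed is regiochemical, with OMe next to the ester-bearing carbon: the diene terminus remote from OMe carries the largest HOMO coefficient and bonds to the beta carbon of the ynoate, which carries the largest LUMO coefficient, so the methoxy-bearing carbon ends up on the alpha carbon. No stereocentre is created in 17, since the bridgehead centres of 16 vanish on aromatisation and both diastereomeric adducts converge. The chain E-alkene is an unactivated dienophile and the C3 silyl ether lies outside every bond change; excess diene, a radical inhibitor and staged heating (cycloaddition before extrusion) are meant to limit diene dimerisation and 1,5-hydrogen shifts.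

Step 8
Reactants: 17 methyl 2-methoxy-6-[(2R,8E)-2-(tert-butyldimethylsilyloxy)heptadec-8-en-1-yl]benzoate
Product: 19 (3R)-8-methoxy-3-[(6E)-pentadec-6-en-1-yl]-3,4-dihydro-1H-isochromen-1-one, via hydroxy ester 18 (not isolated)
Conditions: HF·pyridine, THF, 0 °C → rt; then p-TsOH·H2O (10 mol%), toluene, 60 °C
Reagents that add atoms: none
Why: Fluoride-driven desilylation frees the C3 hydroxyl, which closes the six-membered lactone by acid-catalysed intramolecular transesterification onto the neighbouring benzoate, with C3 retained because its C–O bond is never broken.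

Step 9
Reactants: 19 (3R)-8-methoxy-3-[(6E)-pentadec-6-en-1-yl]-3,4-dihydro-1H-isochromen-1-one
Product: 21 (3R)-8-hydroxy-3-[(6E)-pentadec-6-en-1-yl]-3,4-dihydro-1H-isochromen-1-one, via dichloroboryl aryl ether 20 (not isolated)
Conditions: BCl3 (1 M in CH2Cl2, 1.5 equiv), CH2Cl2, −78 → 0 °C; then H2O
Reagents that add atoms: none
Why: Chelation-directed aryl methyl ether cleavage, in which BCl3 is held between the lactone carbonyl and the peri C8 methoxy oxygen and chloride removes the methyl group by SN2, should free the hydrogen-bonded phenol on hydrolysis without affecting the alkene, the lactone or C3.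

**Compound list**

1 | 1-decyne | CCCCCCCCC#C | starting material
2 | 6-bromohexan-1-ol | OCCCCCCBr | starting material
3 | lithium dec-1-ynide | [Li]C#CCCCCCCCC | intermediate
4 | lithium 6-bromohexan-1-olate | [Li+].[O-]CCCCCCBr | intermediate
5 | lithium hexadec-7-yn-1-olate | [Li+].[O-]CCCCCCC#CCCCCCCCC | intermediate
6 | hexadec-7-yn-1-ol | OCCCCCCC#CCCCCCCCC | intermediate
7 | (7E)-hexadec-7-en-1-ol | CCCCCCCC/C=C/CCCCCCO | intermediate
8 | (7E)-hexadec-7-enal | CCCCCCCC/C=C/CCCCCC=O | intermediate
9 | allenylboronic acid pinacol ester (4,4,5,5-tetramethyl-2-(propa-1,2-dien-1-yl)-1,3,2-dioxaborolane) | C=C=CB1OC(C)(C)C(C)(C)O1 | starting material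
10 | 2-{[(4R,10E)-nonadec-10-en-1-yn-4-yl]oxy}-4,4,5,5-tetramethyl-1,3,2-dioxaborolane | CCCCCCCC/C=C/CCCCC[C@@H](OB1OC(C)(C)C(C)(C)O1)CC#C | intermediate
11 | (4R,10E)-nonadec-10-en-1-yn-4-ol | CCCCCCCC/C=C/CCCCC[C@@H](O)CC#C | intermediate
12 | tert-butyl(dimethyl){[(4R,10E)-nonadec-10-en-1-yn-4-yl]oxy}silane | CCCCCCCC/C=C/CCCCC[C@@H](O[Si](C)(C)C(C)(C)C)CC#C | intermediate
13 | lithium (4R,10E)-4-(tert-butyldimethylsilyloxy)nonadec-10-en-1-yn-1-ide | CCCCCCCC/C=C/CCCCC[C@@H](O[Si](C)(C)C(C)(C)C)CC#C[Li] | intermediate
14 | methyl (5R,11E)-5-(tert-butyldimethylsilyloxy)icos-11-en-2-ynoate | CCCCCCCC/C=C/CCCCC[C@@H](O[Si](C)(C)C(C)(C)C)CC#CC(=O)OC | intermediate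
15 | 1-methoxycyclohexa-1,3-diene | COC1=CC=CCC1 | starting material
16 | methyl 1-methoxy-3-[(2R,8E)-2-(tert-butyldimethylsilyloxy)heptadec-8-en-1-yl]bicyclo[2.2.2]octa-2,5-diene-2-carboxylate (both bridgehead diastereomers) | CCCCCCCC/C=C/CCCCC[C@@H](O[Si](C)(C)C(C)(C)C)CC1=C(C(=O)OC)C2(OC)CCC1C=C2 | intermediate
17 | methyl 2-methoxy-6-[(2R,8E)-2-(tert-butyldimethylsilyloxy)heptadec-8-en-1-yl]benzoate | CCCCCCCC/C=C/CCCCC[C@@H](O[Si](C)(C)C(C)(C)C)Cc1cccc(OC)c1C(=O)OC | intermediate
18 | methyl 2-[(2R,8E)-2-hydroxyheptadec-8-en-1-yl]-6-methoxybenzoate | CCCCCCCC/C=C/CCCCC[C@@H](O)Cc1cccc(OC)c1C(=O)OC | intermediate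
19 | (3R)-8-methoxy-3-[(6E)-pentadec-6-en-1-yl]-3,4-dihydro-1H-isochromen-1-one | CCCCCCCC/C=C/CCCCC[C@@H]1Cc2cccc(OC)c2C(=O)O1 | intermediate
20 | (3R)-8-[(dichloroboranyl)oxy]-3-[(6E)-pentadec-6-en-1-yl]-3,4-dihydro-1H-isochromen-1-one | CCCCCCCC/C=C/CCCCC[C@@H]1Cc2cccc(OB(Cl)Cl)c2C(=O)O1 | intermediate
21 | (3R)-8-hydroxy-3-[(6E)-pentadec-6-en-1-yl]-3,4-dihydro-1H-isochromen-1-one | CCCCCCCC/C=C/CCCCC[C@@H]1Cc2cccc(O)c2C(=O)O1 | target

**Step count**

Total: 9 steps. Longest linear sequence: 9 steps (1 and 2 to 21; 9 and 15 are bought).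

**Steps most likely to fail**

Step 7. The cycloaddition of a beta-alkyl ynoate may be slow compared with thermal consumption of the diene (dimerisation, hydrogen shift to the 2-methoxy isomer), which would show as low conversion or eroded regiocontrol. The fallback keeps the benzannulation but raises the activation of the alkyne by changing its oxidation level. It sets out from 12: lithiation as in step 6 gives 13, which is formylated with DMF (inverse quench into aqueous KH2PO4) to the ynal (5R,11E)-5-(tert-butyldimethylsilyloxy)icos-11-en-2-ynal F1. The aldehyde-activated alkyne should add diene 15 at a much lower temperature (toluene, 90–110 °C) to give the bicyclic enal 1-methoxy-3-[(2R,8E)-2-(tert-butyldimethylsilyloxy)heptadec-8-en-1-yl]bicyclo[2.2.2]octa-2,5-diene-2-carbaldehyde F2. Heating F2 to 160–180 °C should expel ethylene and give 2-methoxy-6-[(2R,8E)-2-(tert-butyldimethylsilyloxy)heptadec-8-en-1-yl]benzaldehyde F3. Pinnick oxidation (NaClO2, NaH2PO4, 2-methylbut-2-ene, t-BuOH/H2O) then gives 2-methoxy-6-[(2R,8E)-2-(tert-butyldimethylsilyloxy)heptadec-8-en-1-yl]benzoic acid F4. HF·pyridine followed by p-TsOH·H2O in warm toluene should pass through the hydroxy acid 2-[(2R,8E)-2-hydroxyheptadec-8-en-1-yl]-6-methoxybenzoic acid F5, which lactonises to 19, where the route is rejoined.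

Step 4. Facial discrimination may be insufficient with an unbranched aliphatic aldehyde, so the enantiomeric purity at C3 could be eroded or the unintended face attacked. The fallback fixes the stereocentre by resolution of an epoxide. It sets out from 8: Corey–Chaykovsky methylenation (Me3SI, NaH, DMSO/THF) gives racemic 2-[(6E)-pentadec-6-en-1-yl]oxirane F6. Hydrolytic kinetic resolution with (R,R)-(salen)Co(OAc) (salen = N,N'-bis(3,5-di-tert-butylsalicylidene)cyclohexane-1,2-diamine; 0.5 mol%, 0.55 equiv H2O) should leave (2R)-2-[(6E)-pentadec-6-en-1-yl]oxirane F7 and convert the other enantiomer into (2S,8E)-heptadec-8-ene-1,2-diol F8, which is removed by chromatography. Opening F7 at its terminal carbon with LiC≡CH·H2NCH2CH2NH2 in DMSO does not touch the C–O stereocentre and should give 11, where the route is rejoined.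

Step 1. SN2 displacement on the aggregated bromo alkoxide may be sluggish, with proton transfer back to the acetylide and elimination competing. The fallback masks the hydroxyl instead. It sets out from 2: dihydropyran with PPTS in CH2Cl2 gives 2-[(6-bromohexyl)oxy]oxane F9. Alkylation of 3 (from 1 and n-BuLi, THF/DMPU) with F9 gives 2-(hexadec-7-yn-1-yloxy)oxane F10. Acid-catalysed methanolysis (p-TsOH·H2O, MeOH, rt) removes the acetal and returns 6.

**Further compounds**

F1 | step 7 | (5R,11E)-5-(tert-butyldimethylsilyloxy)icos-11-en-2-ynal | CCCCCCCC/C=C/CCCCC[C@@H](O[Si](C)(C)C(C)(C)C)CC#CC=O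
F2 | step 7 | 1-methoxy-3-[(2R,8E)-2-(tert-butyldimethylsilyloxy)heptadec-8-en-1-yl]bicyclo[2.2.2]octa-2,5-diene-2-carbaldehyde | CCCCCCCC/C=C/CCCCC[C@@H](O[Si](C)(C)C(C)(C)C)CC1=C(C=O)C2(OC)CCC1C=C2
F3 | step 7 | 2-methoxy-6-[(2R,8E)-2-(tert-butyldimethylsilyloxy)heptadec-8-en-1-yl]benzaldehyde | CCCCCCCC/C=C/CCCCC[C@@H](O[Si](C)(C)C(C)(C)C)Cc1cccc(OC)c1C=O
F4 | step 7 | 2-methoxy-6-[(2R,8E)-2-(tert-butyldimethylsilyloxy)heptadec-8-en-1-yl]benzoic acid | CCCCCCCC/C=C/CCCCC[C@@H](O[Si](C)(C)C(C)(C)C)Cc1cccc(OC)c1C(=O)O
F5 | step 7 | 2-[(2R,8E)-2-hydroxyheptadec-8-en-1-yl]-6-methoxybenzoic acid | CCCCCCCC/C=C/CCCCC[C@@H](O)Cc1cccc(OC)c1C(=O)O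
F6 | step 4 | rac-2-[(6E)-pentadec-6-en-1-yl]oxirane | CCCCCCCC/C=C/CCCCCC1CO1
F7 | step 4 | (2R)-2-[(6E)-pentadec-6-en-1-yl]oxirane | CCCCCCCC/C=C/CCCCC[C@@H]1CO1
F8 | step 4 | (2S,8E)-heptadec-8-ene-1,2-diol | CCCCCCCC/C=C/CCCCC[C@H](O)CO
F9 | step 1 | 2-[(6-bromohexyl)oxy]oxane | BrCCCCCCOC1CCCCO1
F10 | step 1 | 2-(hexadec-7-yn-1-yloxy)oxane | CCCCCCCCC#CCCCCCCOC1CCCCO1
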